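Locants used throughout: lactone O1, C2 (carbonyl), C3, C4, C5 (OCH2). C7' is the CH2 between C3 and ring A (C1'–C6'), and C7'' is the CH2 between C4 and ring B.

## Structural features

The target 15 is a γ-butyrolactone whose C3 carries, through C7', ring A (2,4-dihydroxy-3-methoxyphenyl) and whose C4 carries, through C7'', ring B (4-hydroxy-3-methoxyphenyl). C3 and C4 are the only stereocentres; they are neighbours, both are R, and the two benzyl arms are trans. C3 lies next to the carbonyl and can be equilibrated (trans is the stable arrangement), whereas C4 has no such outlet once C5 is an alcohol carbon, so its absolute configuration must be set correctly and kept. The fragile points are the three free phenols, above all the oxidation-prone trioxygenated ring A, and the lactone, which base opens or epimerizes at C3. The real difficulty is the near-symmetry: the two arms differ only in the 2'-hydroxyl, and C2 and C5 are the same one-carbon unit at two oxidation levels, so absolute configuration and the choice of carbonyl carbon must both be decided with little built-in bias. The key step uses the fact that C2 and C5 are single carbons on the adjacent C3 and C4, so both can come from carbon monoxide delivered to one face of a C3=C4 double bond flanked by C7' and C7''. The 2'-hydroxyl of ring A is the one group that can reach C2 through a six-membered ring (C5 would need seven), and this later tells the two carboxyl carbons apart.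

## Logic of the disconnections

**15 from 13 (through 14).** Backwards, the O1–C2 bond is cut, C2 is handed to the 2'-oxygen as an aryl ester, and C5 is raised from CH2OH to CO2H. In 15 the two one-carbon units differ only in oxidation level; in 13 they are an aryl lactone and a free acid, which a reagent can distinguish. The gain is that the problem shrinks to reducing a free acid beside an ester. The forward step demands a hydride source that touches only the free acid at C5. The new hydroxyl of 14 must then take C2 over from the phenol (five-membered alkyl lactone replacing six-membered aryl lactone, downhill) without disturbing C3 or C4.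

**13 from 11 (through 12).** The O2'–C2 aryl ester bond is cut and all five acidic OH groups (three phenols, two carboxyls) are capped with benzyl. This gives an open-chain, fully protected threo diester with no free phenol to interfere with oxidative palladium chemistry. The demand is that one hydrogenolysis frees all five groups (12) and that acid closes only the six-membered ring from O2' to C2.

**11 from 8, 9 and 10.** The bonds C2–C3 and C4–C5 are cut, and the two ester alkoxy groups return to 10. Both carboxyl carbons are one-carbon units on neighbouring carbons, which is the pattern left by double carbonylation of an alkene, so each molecule of 11 is traced back to one molecule of 8, two of 9 and two of 10. Two carbons and both stereocentres disappear at once, leaving a flat, achiral E alkene. The forward step must add both groups syn and to one enantiotopic face, and must not let the double bond migrate.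

**8 from 5 and 7.** The C3=C4 double bond is cut. Both halves are then simple allylarenes of comparable reactivity. The demand is E geometry, because it fixes the relative configuration of 11, and cross coupling in preference to homodimerization.

**5 from 4, 4 from 3, 3 from 1 and 2.** The two O–benzyl bonds are cut, then the C1'–C7' aryl–allyl bond, which a [3,3] shift traces back to an O–allyl bond. This reduces ring A to a symmetric commercial diol and a three-carbon halide. The demands are mono-allylation of a symmetric diol and rearrangement to the correct ring carbon.

**7 from 6.** The O–benzyl bond is cut, leaving a commercial allylphenol. Only a routine etherification is required.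

## Other disconnections considered

Alternative 1: The cut is the C1'–C7' bond, with the 2'-oxygen temporarily bonded to C2. In the forward key step, 1 condenses under strong acid (Pechmann type) with the hydroxymethylene lactone A1. The ring carbon of 1 attacks the formyl-derived carbon, the adjacent hydroxyl takes C2 from the lactone oxygen, and the coumarin A2 results with C5 as a free alcohol.
- In its favour: 1 is used unprotected and its symmetry removes any regiochemical question on the arene. C4 arrives in A1 from established asymmetric lactone chemistry, so no unproven enantioselective catalysis is needed; on mechanistic certainty this plan is the better one.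
- Equal: it uses the 2'-oxygen as a temporary acyl carrier, exactly as the chosen plan does.
- Against: in A2 the stereocentre C4 is allylic to the coumarin double bond and carries a hydroxymethyl group, so hot strong acid can dehydrate or shift the double bond and erase it. Formyl-type partners are the less reliable class in this condensation. A2 still needs hydrogenation of the C3–C7' double bond (C3 uncontrolled, though correctable), acyl transfer back to the five-membered lactone and removal of the sulfonate.
- Step economy: with the steps needed to reach A1, an estimated nine to ten linear steps, against eight (seven linear) here. The chosen plan is shorter and convergent and sets both centres in one event, at the price of higher risk in that event.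

Alternative 2: The cuts are C1'–C6' and C2'–C3', so ring A is built from acyclic pieces. In the forward key step the malonate A3 adds to the enone A4 (Michael), and the enolate on the methoxy-bearing carbon closes onto one malonate ester (Claisen type) to give A5.
- In its favour: the 2',3',4' oxygen pattern is fixed by construction. This equals the chosen plan, where the symmetric diol and a rearrangement with a single possible outcome give the same certainty.
- Better: no oxidation-prone phenol is carried, and both stereocentres are in place beforehand through known trans-selective lactone chemistry.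
- Against: the alkoxide needed for ring closure also opens the butyrolactone and epimerizes C3, and A4 polymerizes readily. A5 is still an ester loss, a dehydrogenation and a debenzylation away from 15.
- Structure and step economy: this plan spends its key step on six carbons that can be bought as an arene and leaves the hard part (C3/C4) to earlier chemistry. It is clearly the longest of the four.

Alternative 3: The cuts are C2–C3 and O1–C2. In the forward key step the styrene A6 is reduced at a cathode under carbon dioxide A7 with a proton donor. The radical anion is carboxylated at the carbon remote from ring A (C3), the benzylic carbon C7' is protonated, and acidification closes the lactone A8.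
- Better: the one-carbon source is safer than 9. The lactone is formed directly at the right oxidation level, so no carboxyl differentiation is needed. A8 is one hydrogenolysis from 15.
- Equal: C3 is formed without control but is thermodynamically correctable.
- Against: C4 must be installed earlier in A6 by a separate asymmetric synthesis. The trialkoxy-substituted styrene is hard to reduce, and at such potentials benzyl ether cleavage and reduction of A7 compete. Carboxylation next to a branched carbon, double carboxylation and carbonate formation at the free hydroxyl are further hazards, and the method is established only for simple styrenes.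
- Step economy: the endgame is shorter, but the overall count is estimated as equal or longer because of the route to A6. The chosen plan creates both centres from an achiral alkene in one step.

Key step: step 6

Assumption (remark on the chemistry): the alcohol component of the carbonylation is treated as a carboxyl protecting group and is chosen as benzyl alcohol 10, so that one hydrogenolysis strips 11 of all five benzyl groups and no saponification of an epimerizable diester is needed. The bonds formed, the open-chain succinate skeleton and its (2R,3R) configuration are unchanged; (2R,3R) maps onto (3R,4R) in 15 because the substituent ranking at both centres stays the same.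

## Route

Step 1
Reactants: 1 2-methoxyresorcinol (2-methoxybenzene-1,3-diol); 2 allyl bromide (3-bromoprop-1-ene)
Product: 3 2-methoxy-3-(prop-2-en-1-yloxy)phenol
Conditions: 1 (1.5 equiv), 2 (1.0 equiv), K2CO3 (1.1 equiv), acetone, 56 °C; excess 1 recovered
Reagents that add atoms: none
Why: Williamson O-alkylation of the phenoxide (SN2 on the allylic bromide); the two hydroxyls of 1 are equivalent, so an excess of 1 keeps the bis-ether low and 3 is separated from recovered 1 by chromatography.

Step 2
Reactants: 3 2-methoxy-3-(prop-2-en-1-yloxy)phenol
Product: 4 2-methoxy-4-(prop-2-en-1-yl)benzene-1,3-diol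
Conditions: N,N-diethylaniline, 195 °C, argon
Reagents that add atoms: none
Why: Aromatic Claisen rearrangement, a concerted [3,3] shift to the free ortho carbon followed by tautomerization to the phenol; the other ortho carbon carries the methoxy group, and onward migration to the para carbon would give the same compound because that carbon is ortho to the second hydroxyl of the symmetric diol.

Step 3
Reactants: 4 2-methoxy-4-(prop-2-en-1-yl)benzene-1,3-diol
Product: 5 1,3-bis(benzyloxy)-2-methoxy-4-(prop-2-en-1-yl)benzene (ring A allylarene)
Conditions: BnBr (2.4 equiv), K2CO3 (3 equiv), KI (cat.), DMF, 60 °C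
Reagents that add atoms: benzyl bromide, BrCc1ccccc1
Why: Double Williamson benzylation; K2CO3 is too weak to move the allyl double bond into conjugation, and iodide catalysis with mild heating should carry the hindered 2'-hydroxyl to completion.

Step 4
Reactants: 6 eugenol (2-methoxy-4-(prop-2-en-1-yl)phenol)
Product: 7 O-benzyleugenol (1-(benzyloxy)-2-methoxy-4-(prop-2-en-1-yl)benzene)
Conditions: BnBr (1.1 equiv), K2CO3 (1.5 equiv), acetone, 56 °C
Reagents that add atoms: benzyl bromide, BrCc1ccccc1
Why: Williamson benzylation of the single phenol; the allyl group is inert to these conditions.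

Step 5
Reactants: 5 ring A allylarene; 7 O-benzyleugenol
Product: 8 (E)-1-[2,4-bis(benzyloxy)-3-methoxyphenyl]-4-[4-(benzyloxy)-3-methoxyphenyl]but-2-ene
Conditions: 7 (3 equiv), second-generation Grubbs catalyst (3 mol%), 1,4-benzoquinone (10 mol%), CH2Cl2, 40 °C, argon sweep; SiO2, then AgNO3-impregnated SiO2
Reagents that add atoms: none
Why: Olefin cross-metathesis (Chauvin mechanism) between two unhindered allylarenes with loss of ethene; excess 7 channels 5 into the cross product, secondary metathesis equilibrates toward the more stable E isomer, and benzoquinone suppresses ruthenium hydride migration of the double bond. The homodimer of 7 and the minor Z isomer (bound more strongly by silver ion) are removed by chromatography.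

Step 6
Reactants: 8 (E)-1-[2,4-bis(benzyloxy)-3-methoxyphenyl]-4-[4-(benzyloxy)-3-methoxyphenyl]but-2-ene; 9 carbon monoxide; 10 benzyl alcohol
Product: 11 dibenzyl (2R,3R)-2-[2,4-bis(benzyloxy)-3-methoxybenzyl]-3-[4-(benzyloxy)-3-methoxybenzyl]butanedioate
Conditions: Pd(OCOCF3)2 (5 mol%), 2,2'-(propane-2,2-diyl)bis(4-phenyl-4,5-dihydrooxazole) (6 mol%; the enantiomer that gives (2R,3R)-11, chosen by trial), 1,4-benzoquinone (1.5 equiv), 9 (5 bar), 10 (6 equiv), THF, 3 Å MS, 20 °C; two molecules of 9 and two of 10 are consumed per molecule of 8
Reagents that add atoms: carbon monoxide, [C-]#[O+]; benzyl alcohol, OCc1ccccc1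
Why: Proposed new method: the bis(oxazoline) complex of divalent palladium should take up CO and benzyl alcohol to give a benzyloxycarbonyl–palladium species; the E alkene binds through one enantiotopic face and inserts syn into the Pd–CO2Bn bond, the alkyl–palladium so formed (held as a five-membered chelate by the new ester carbonyl, which disfavours β-hydride elimination) inserts a second CO with retention, and a second benzyl alcohol cleaves the acyl–palladium bond to release 11 and zerovalent palladium, which benzoquinone and the liberated acid return to the divalent state. Each molecule of 11 therefore contains two molecules of 9 and two of 10 added to one molecule of 8. The closest known reaction types are the syn-specific but racemic palladium-catalysed oxidative bis(alkoxycarbonylation) of 1,2-disubstituted internal alkenes and the enantioselective bis(alkoxycarbonylation) of styrenes with chiral ligands; their combination on a trans-1,2-dialkyl alkene is not established. No ring is closed; the new bonds are C2–C3 and C4–C5. The relative configuration of C3 and C4 follows from syn addition to the E double bond (threo), and the absolute configuration of both centres together from the alkene face that the chiral ligand admits. Regiochemistry does not arise because both alkene carbons receive the same group, so either order of bond formation on a given face gives the same enantiomer, and the trans alkene bound to palladium keeps a twofold axis through the metal that matches the twofold axis of the ligand. The step also needs chemoselectivity against palladium hydride migration of the doubly benzylic–allylic double bond and against mono-carbonylation by β-hydride elimination; CO pressure, low temperature, excess benzoquinone as hydride scavenger and the chelated alkyl intermediate are relied on for this.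

Step 7
Reactants: 11 dibenzyl (2R,3R)-2-[2,4-bis(benzyloxy)-3-methoxybenzyl]-3-[4-(benzyloxy)-3-methoxybenzyl]butanedioate
Product: 13 (2R)-2-[(3R)-7-hydroxy-8-methoxy-2-oxo-3,4-dihydro-2H-chromen-3-yl]-3-(4-hydroxy-3-methoxyphenyl)propanoic acid, via triphenol diacid 12 (not isolated)
Conditions: H2 (1 atm), 10% Pd/C, THF–EtOAc, 20 °C; filter under argon; then TsOH·H2O (10 mol%), toluene–1,4-dioxane, 4 Å MS, 90 °C
Reagents that add atoms: none
Why: Hydrogenolysis of two benzyl esters and three benzyl ethers gives 12; acid-catalysed lactonization then joins the 2'-hydroxyl to C2 through a six-membered ring (dihydrocoumarin formation), the only phenol–carboxyl pair that can close a ring smaller than seven, so C5 remains a free acid. Neither operation touches C3 or C4, and a transient cyclic anhydride would be opened by the same phenol to the same product.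

Step 8
Reactants: 13 (2R)-2-[(3R)-7-hydroxy-8-methoxy-2-oxo-3,4-dihydro-2H-chromen-3-yl]-3-(4-hydroxy-3-methoxyphenyl)propanoic acid
Product: 15 (3R,4R)-3-[(2,4-dihydroxy-3-methoxyphenyl)methyl]-4-[(4-hydroxy-3-methoxyphenyl)methyl]oxolan-2-one, via hydroxymethyl dihydrocoumarin 14 (not isolated)
Conditions: BH3·THF (4 equiv), THF, −10 to 20 °C; then 1 M HCl (aq), 20 °C
Reagents that add atoms: none
Why: Borane reduces a free carboxylic acid (through its acyloxyborane) much faster than an ester, so only C5 is taken to CH2OH while the aryl lactone survives; the phenols merely consume hydride and are restored on work-up. On acidic work-up the C5 hydroxyl of 14 attacks C2 (5-exo-trig acyl transfer) and expels the ring A phenol, a downhill exchange of aryl ester for alkyl γ-lactone; C4 is untouched and C3 keeps its configuration, trans being the thermodynamic arrangement in any case.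

## Compound list

```
1 | 2-methoxyresorcinol (2-methoxybenzene-1,3-diol) | COc1c(O)cccc1O | starting material
2 | allyl bromide (3-bromoprop-1-ene) | C=CCBr | starting material
3 | 2-methoxy-3-(prop-2-en-1-yloxy)phenol | COc1c(O)cccc1OCC=C | intermediate
4 | 2-methoxy-4-(prop-2-en-1-yl)benzene-1,3-diol | COc1c(O)ccc(CC=C)c1O | intermediate
5 | 1,3-bis(benzyloxy)-2-methoxy-4-(prop-2-en-1-yl)benzene | COc1c(OCc2ccccc2)ccc(CC=C)c1OCc1ccccc1 | intermediate
6 | eugenol (2-methoxy-4-(prop-2-en-1-yl)phenol) | COc1cc(CC=C)ccc1O | starting material
7 | O-benzyleugenol (1-(benzyloxy)-2-methoxy-4-(prop-2-en-1-yl)benzene) | COc1cc(CC=C)ccc1OCc1ccccc1 | intermediate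
8 | (E)-1-[2,4-bis(benzyloxy)-3-methoxyphenyl]-4-[4-(benzyloxy)-3-methoxyphenyl]but-2-ene | COc1cc(C/C=C/Cc2ccc(OCc3ccccc3)c(OC)c2OCc2ccccc2)ccc1OCc1ccccc1 | intermediate
9 | carbon monoxide | [C-]#[O+] | starting material
10 | benzyl alcohol | OCc1ccccc1 | starting material
11 | dibenzyl (2R,3R)-2-[2,4-bis(benzyloxy)-3-methoxybenzyl]-3-[4-(benzyloxy)-3-methoxybenzyl]butanedioate | COc1cc(C[C@@H](C(=O)OCc2ccccc2)[C@@H](Cc2ccc(OCc3ccccc3)c(OC)c2OCc2ccccc2)C(=O)OCc2ccccc2)ccc1OCc1ccccc1 | intermediate
12 | (2R,3R)-2-[(2,4-dihydroxy-3-methoxyphenyl)methyl]-3-[(4-hydroxy-3-methoxyphenyl)methyl]butanedioic acid (triphenol diacid, not isolated) | COc1cc(C[C@@H](C(=O)O)[C@@H](Cc2ccc(O)c(OC)c2O)C(=O)O)ccc1O | intermediate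
13 | (2R)-2-[(3R)-7-hydroxy-8-methoxy-2-oxo-3,4-dihydro-2H-chromen-3-yl]-3-(4-hydroxy-3-methoxyphenyl)propanoic acid | COc1cc(C[C@@H](C(=O)O)[C@H]2Cc3ccc(O)c(OC)c3OC2=O)ccc1O | intermediate
14 | (3R)-7-hydroxy-3-[(2R)-1-hydroxy-3-(4-hydroxy-3-methoxyphenyl)propan-2-yl]-8-methoxy-3,4-dihydro-2H-chromen-2-one (hydroxymethyl dihydrocoumarin, not isolated) | COc1cc(C[C@@H](CO)[C@H]2Cc3ccc(O)c(OC)c3OC2=O)ccc1O | intermediate
15 | (3R,4R)-3-[(2,4-dihydroxy-3-methoxyphenyl)methyl]-4-[(4-hydroxy-3-methoxyphenyl)methyl]oxolan-2-one | COc1cc(C[C@H]2COC(=O)[C@@H]2Cc2ccc(O)c(OC)c2O)ccc1O | target
```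

Total step count: 8. Longest linear sequence: 7 steps (steps 1, 2, 3, 5, 6, 7, 8); step 4 is the side branch.

## Least certain steps

**Step 6 (key step).** The most likely failure is poor enantioface selection, because the two alkene substituents are both CH2Ar and offer the ligand little to grip beyond the quadrant fit of a trans alkene. The second is palladium hydride migration of the doubly activated double bond into conjugation with either ring, after which carbonylation would take place on the wrong carbons. The fallback uses known chemistry, sets out from 8 and comes back at 11. The racemic, syn-specific bis(alkoxycarbonylation) would be run with Pd(OCOCF3)2 and an achiral N,N'-diaryl α-diimine ligand (for example N,N'-bis(2,6-dimethylphenyl)butane-2,3-diimine), 1,4-benzoquinone, TsOH·H2O (cat.), 9 and 10 in THF. This should give the threo diester as a racemate, that is 11 together with dibenzyl (2S,3S)-2-[2,4-bis(benzyloxy)-3-methoxybenzyl]-3-[4-(benzyloxy)-3-methoxybenzyl]butanedioate F1. The enantiomers would be separated by preparative chromatography on a chiral stationary phase, and the route is rejoined at 11.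

**Step 5.** Incomplete geometric control is the main concern: residual Z alkene would be carried by the syn-specific key step into the erythro diastereomer of 11, which then has to be removed by crystallization or chromatography. Statistical homodimerization and ruthenium hydride double-bond migration would lower the return further. The fallback is an E-selective Julia–Kocienski olefination that sets out from 5 and 7 and comes back at 8. 7 would be cleaved with OsO4 (cat.)/NaIO4 and 2,6-lutidine in dioxane–water to [4-(benzyloxy)-3-methoxyphenyl]acetaldehyde F2. 5 would be cleaved in the same way and the crude aldehyde reduced with NaBH4 in methanol to 2-[2,4-bis(benzyloxy)-3-methoxyphenyl]ethanol F3. A Mitsunobu reaction with 1-phenyl-1H-tetrazole-5-thiol (PPh3, DIAD) should give 5-({2-[2,4-bis(benzyloxy)-3-methoxyphenyl]ethyl}sulfanyl)-1-phenyl-1H-tetrazole F4, and oxidation with H2O2 and (NH4)6Mo7O24 should give 5-({2-[2,4-bis(benzyloxy)-3-methoxyphenyl]ethyl}sulfonyl)-1-phenyl-1H-tetrazole F5. Deprotonation of F5 with KN(SiMe3)2 in DME at −60 °C and addition of F2 should give 8.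

**Step 8.** Over-reduction of the aryl lactone by borane is the main risk. Incomplete reduction is the other, because the phenols consume hydride and the triphenol dissolves poorly. The fallback sets out from 13 and comes back at 15; it moves the differentiation into a robust alkyl ester before any hydride is used.
- Direct base-mediated methanolysis of 13 is avoided: the neighbouring carboxylate would displace the phenoxide, and the resulting cyclic anhydride could be opened by methanol at either carbonyl, which would lose the differentiation.
- Diphenyldiazomethane (EtOAc, 20 °C), which esterifies carboxylic acids but not phenols under neutral conditions, should instead convert 13 into diphenylmethyl (2R)-2-[(3R)-7-hydroxy-8-methoxy-2-oxo-3,4-dihydro-2H-chromen-3-yl]-3-(4-hydroxy-3-methoxyphenyl)propanoate F6.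
- Methanolysis of the aryl lactone (MeOH, Et3N (cat.), 20 °C, neutralized before concentration) should then give 1-(diphenylmethyl) 4-methyl (2R,3R)-3-[(2,4-dihydroxy-3-methoxyphenyl)methyl]-2-[(4-hydroxy-3-methoxyphenyl)methyl]butanedioate F7.
- Hydrogenolysis (H2, 10% Pd/C, EtOAc) should free the C5 carboxyl as (2R,3R)-3-[(2,4-dihydroxy-3-methoxyphenyl)methyl]-2-[(4-hydroxy-3-methoxyphenyl)methyl]-4-methoxy-4-oxobutanoic acid F8.
- BH3·THF then reduces the free acid beside the methyl ester, a well-established selectivity, to methyl (2R,3R)-2-[(2,4-dihydroxy-3-methoxyphenyl)methyl]-3-(hydroxymethyl)-4-(4-hydroxy-3-methoxyphenyl)butanoate F9.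
- TsOH·H2O (cat.) in toluene should close F9 to 15.
- Any cis lactone formed through C3 epimerization would be returned to the trans isomer by equilibration with an amidine base.

**Step 7.** The hot acid stage may give incomplete or unselective dehydrative closure (intermolecular aryl esters, cyclic anhydride) and oxidative darkening of the electron-rich triphenol. The fallback sets out from 12 (made from 11 by the same hydrogenolysis) and comes back at 13. N,N'-dicyclohexylcarbodiimide (1.05 equiv, THF, 0 °C) should convert the vicinal diacid into (3R,4R)-3-[(2,4-dihydroxy-3-methoxyphenyl)methyl]-4-[(4-hydroxy-3-methoxyphenyl)methyl]oxolane-2,5-dione F10. Et3N (cat.) then lets the 2'-hydroxyl open the anhydride at C2 (six-membered ring in preference to seven), giving 13 at room temperature without strong acid. No external nucleophile is present, so reversible return to the anhydride can only lead back to 13.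

## Further compounds

```
F1 | step 6 | dibenzyl (2S,3S)-2-[2,4-bis(benzyloxy)-3-methoxybenzyl]-3-[4-(benzyloxy)-3-methoxybenzyl]butanedioate | COc1cc(C[C@H](C(=O)OCc2ccccc2)[C@H](Cc2ccc(OCc3ccccc3)c(OC)c2OCc2ccccc2)C(=O)OCc2ccccc2)ccc1OCc1ccccc1
F2 | step 5 | [4-(benzyloxy)-3-methoxyphenyl]acetaldehyde | COc1cc(CC=O)ccc1OCc1ccccc1
F3 | step 5 | 2-[2,4-bis(benzyloxy)-3-methoxyphenyl]ethanol | COc1c(OCc2ccccc2)ccc(CCO)c1OCc1ccccc1
F4 | step 5 | 5-({2-[2,4-bis(benzyloxy)-3-methoxyphenyl]ethyl}sulfanyl)-1-phenyl-1H-tetrazole | COc1c(OCc2ccccc2)ccc(CCSc2nnnn2-c2ccccc2)c1OCc1ccccc1
F5 | step 5 | 5-({2-[2,4-bis(benzyloxy)-3-methoxyphenyl]ethyl}sulfonyl)-1-phenyl-1H-tetrazole | COc1c(OCc2ccccc2)ccc(CCS(=O)(=O)c2nnnn2-c2ccccc2)c1OCc1ccccc1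
F6 | step 8 | diphenylmethyl (2R)-2-[(3R)-7-hydroxy-8-methoxy-2-oxo-3,4-dihydro-2H-chromen-3-yl]-3-(4-hydroxy-3-methoxyphenyl)propanoate | COc1cc(C[C@@H](C(=O)OC(c2ccccc2)c2ccccc2)[C@H]2Cc3ccc(O)c(OC)c3OC2=O)ccc1O
F7 | step 8 | 1-(diphenylmethyl) 4-methyl (2R,3R)-3-[(2,4-dihydroxy-3-methoxyphenyl)methyl]-2-[(4-hydroxy-3-methoxyphenyl)methyl]butanedioate | COc1cc(C[C@@H](C(=O)OC(c2ccccc2)c2ccccc2)[C@@H](Cc2ccc(O)c(OC)c2O)C(=O)OC)ccc1O
F8 | step 8 | (2R,3R)-3-[(2,4-dihydroxy-3-methoxyphenyl)methyl]-2-[(4-hydroxy-3-methoxyphenyl)methyl]-4-methoxy-4-oxobutanoic acid | COc1cc(C[C@@H](C(=O)O)[C@@H](Cc2ccc(O)c(OC)c2O)C(=O)OC)ccc1O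
F9 | step 8 | methyl (2R,3R)-2-[(2,4-dihydroxy-3-methoxyphenyl)methyl]-3-(hydroxymethyl)-4-(4-hydroxy-3-methoxyphenyl)butanoate | COc1cc(C[C@@H](CO)[C@@H](Cc2ccc(O)c(OC)c2O)C(=O)OC)ccc1O
F10 | step 7 | (3R,4R)-3-[(2,4-dihydroxy-3-methoxyphenyl)methyl]-4-[(4-hydroxy-3-methoxyphenyl)methyl]oxolane-2,5-dione | COc1cc(C[C@H]2C(=O)OC(=O)[C@@H]2Cc2ccc(O)c(OC)c2O)ccc1O
A1 | alternative 1 | 4-{[(3R)-4-(hydroxymethylidene)-5-oxooxolan-3-yl]methyl}-2-methoxyphenyl 4-methylbenzenesulfonate (enol geometry not specified) | O=C1OC[C@H](Cc2ccc(OS(=O)(=O)c3ccc(C)cc3)c(OC)c2)C1=CO
A2 | alternative 1 | 7-hydroxy-3-[(2R)-1-hydroxy-3-(3-methoxy-4-tosyloxyphenyl)propan-2-yl]-8-methoxycoumarin | O=c1oc2c(OC)c(O)ccc2cc1[C@H](CO)Cc1ccc(OS(=O)(=O)c2ccc(C)cc2)c(OC)c1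
A3 | alternative 2 | dimethyl 2-{[(3R,4R)-4-[4-(benzyloxy)-3-methoxybenzyl]-2-oxooxolan-3-yl]methyl}propanedioate | COc1cc(C[C@H]2COC(=O)[C@@H]2CC(C(=O)OC)C(=O)OC)ccc1OCc1ccccc1
A4 | alternative 2 | 1-methoxybut-3-en-2-one | COCC(=O)C=C
A5 | alternative 2 | methyl 1-{[(3R,4R)-4-[4-(benzyloxy)-3-methoxybenzyl]-2-oxooxolan-3-yl]methyl}-3-methoxy-2,4-dioxocyclohexane-1-carboxylate (epimers at the cyclohexane carbons) | COc1cc(C[C@H]2COC(=O)[C@@H]2CC2(C(=O)OC)CCC(=O)C(OC)C2=O)ccc1OCc1ccccc1
A6 | alternative 3 | (2R,3E)-2-[4-(benzyloxy)-3-methoxybenzyl]-4-[2,4-bis(benzyloxy)-3-methoxyphenyl]but-3-en-1-ol | COc1cc(C[C@@H](CO)/C=C/c2ccc(OCc3ccccc3)c(OC)c2OCc2ccccc2)ccc1OCc1ccccc1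
A7 | alternative 3 | carbon dioxide | O=C=O
A8 | alternative 3 | (3R,4R)-3-[2,4-bis(benzyloxy)-3-methoxybenzyl]-4-[4-(benzyloxy)-3-methoxybenzyl]oxolan-2-one | COc1cc(C[C@H]2COC(=O)[C@@H]2Cc2ccc(OCc3ccccc3)c(OC)c2OCc2ccccc2)ccc1OCc1ccccc1
```
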